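**Retrosynth­etic overview**
1. Target ⇐ stepwise acylation of a cis-fused daucene core: tiglate on C10–OH, 4-acetoxybenzoate on C6–OH, and the phenol freed last by a lipase that touches none of the other esters.
2. C4 carbinol ⇐ isopropyl addition to a C4 ketone from the convex face; C4=O and C6–OH ⇐ N–O cleavage of an isoxazoline.
3. Five-membered ring (ring A, formed second) ⇐ intramolecular nitrile oxide cycloaddition across C5=C6 of a cyclohepta-1,4-diene, which sets C5 and C6.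
4. Seven-membered ring (ring B, formed first) ⇐ ring-closing metathesis at C8=C9.
5. C10/C1 ⇐ catalytic Sharpless epoxidation of an achiral (Z)-allylic alcohol (first stereocentres), then alkynylalane opening at the tertiary epoxide carbon with inversion.

Assumption: daucane numbering is used for ring compounds (ring A = C1–C5, ring B = C5–C10 + C1; C1 carries the angular methyl, C4 the isopropyl, C8 the vinylic methyl), and metal alkoxides, enolates and ammonium salts that exist only before aqueous work-up are not numbered.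
Abbreviations: TBDPS = tert-butyl(diphenyl)silyl; PMB = 4-methoxybenzyl; TES = triethylsilyl.

Step 1
Reactants: 1 pent-4-yn-1-ol
Product: 2 tert-butyl(pent-4-yn-1-yloxy)diphenylsilane
Conditions: TBDPSCl, imidazole, DMF, rt
Reagents that add atoms: tert-butyl(chloro)diphenylsilane, CC(C)(C)[Si](Cl)(c1ccccc1)c1ccccc1
Why: Imidazole-promoted O-silylation protects the primary alcohol as a robust silyl ether; no stereocentre is involved.

Step 2
Reactants: 2 tert-butyl(pent-4-yn-1-yloxy)diphenylsilane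
Product: 4 ethyl 6-(TBDPS-oxy)hex-2-ynoate, via lithium acetylide 3 (not isolated)
Conditions: n-BuLi, THF, −78 °C; ClCO2Et, −78 → 0 °C
Reagents that add atoms: ethyl chloroformate, CCOC(Cl)=O
Why: Deprotonation of the terminal alkyne and C-acylation of the acetylide by the chloroformate gives the alkynoate.

Step 3
Reactants: 4 ethyl 6-(TBDPS-oxy)hex-2-ynoate
Product: 5 ethyl (2Z)-6-(TBDPS-oxy)-3-methylhex-2-enoate
Conditions: Me2CuLi (from MeLi, CuI), THF, −78 °C; MeOH then aq. NH4Cl at −78 °C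
Reagents that add atoms: lithium dimethylcuprate, [Li+].C[Cu-]C
Why: Syn carbocupration (conjugate addition) of the ynoate with cold protonation places methyl trans to the ester, giving the (Z)-enoate.

Step 4
Reactants: 5 ethyl (2Z)-6-(TBDPS-oxy)-3-methylhex-2-enoate
Product: 6 (2Z)-6-(TBDPS-oxy)-3-methylhex-2-en-1-ol
Conditions: i-Bu2AlH, CH2Cl2, −78 °C; aq. Rochelle salt
Reagents that add atoms: none
Why: 1,2-Reduction of the enoate by the aluminium hydride gives the allylic alcohol with the alkene geometry intact.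

Step 5
Reactants: 6 (2Z)-6-(TBDPS-oxy)-3-methylhex-2-en-1-ol
Product: 7 [(2S,3R)-3-methyl-3-(3-(TBDPS-oxy)propyl)oxiran-2-yl]methanol
Conditions: Ti(OiPr)4 (10 mol %), L-(+)-diethyl tartrate (12 mol %), t-BuOOH, 4 Å MS, CH2Cl2, −20 °C
Reagents that add atoms: tert-butyl hydroperoxide, CC(C)(C)OO
Why: Katsuki–Sharpless asymmetric epoxidation with the catalytic titanium–L-tartrate complex delivers oxygen to one alkene face and sets the first two stereocentres, C10 (2S) and C1 (3R).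

Step 6
Reactants: 8 3-chloro-2-methylprop-1-ene; 9 ethynylmagnesium bromide
Product: 10 2-methylpent-1-en-4-yne
Conditions: CuCl (5 mol %), THF, 50 °C
Reagents that add atoms: none
Why: Copper-catalysed allylic substitution of the chloride by the alkynyl Grignard reagent gives the skipped enyne.

Step 7
Reactants: 10 2-methylpent-1-en-4-yne; 7 [(2S,3R)-3-methyl-3-(3-(TBDPS-oxy)propyl)oxiran-2-yl]methanol
Product: 13 (2R,3R)-3-(3-(TBDPS-oxy)propyl)-3,7-dimethyloct-7-en-4-yne-1,2-diol, via alkynyllithium 11 (not isolated), via diethylalkynylalane 12 (not isolated)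
Conditions: 10, n-BuLi, toluene, 0 °C; Et2AlCl; then 7, 0 °C → rt; aq. Rochelle salt
Reagents that add atoms: none
Why: Hydroxyl-assisted alkynylalane opening of the 2,3-epoxy alcohol occurs at the tertiary, cation-stabilising C3 with inversion (SN2-type), creating quaternary C1 with C10–O untouched.

Step 8
Reactants: 13 (2R,3R)-3-(3-(TBDPS-oxy)propyl)-3,7-dimethyloct-7-en-4-yne-1,2-diol
Product: 14 (2R,3R,4Z)-3-(3-(TBDPS-oxy)propyl)-3,7-dimethylocta-4,7-diene-1,2-diol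
Conditions: H2 (1 atm), Pd/CaCO3 poisoned with Pb(OAc)2, quinoline, EtOAc, rt
Reagents that add atoms: none
Why: Lindlar semihydrogenation adds H2 syn to give the (Z)-alkene needed inside ring B, and the 1,1-disubstituted alkene is not reduced.

Step 9
Reactants: 14 (2R,3R,4Z)-3-(3-(TBDPS-oxy)propyl)-3,7-dimethylocta-4,7-diene-1,2-diol
Product: 16 tert-butyl({(4R,5Z)-4,8-dimethyl-4-[(2R)-oxiran-2-yl]nona-5,8-dien-1-yl}oxy)diphenylsilane, via primary tosylate 15 (not isolated)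
Conditions: NaH, N-tosylimidazole, THF, 0 °C → rt
Reagents that add atoms: none
Why: Selective sulfonylation of the primary hydroxyl and intramolecular Williamson closure by the C10 alkoxide give the terminal epoxide with retention at C10.

Step 10
Reactants: 16 tert-butyl({(4R,5Z)-4,8-dimethyl-4-[(2R)-oxiran-2-yl]nona-5,8-dien-1-yl}oxy)diphenylsilane
Product: 18 (3S,4R,5Z)-4-(3-(TBDPS-oxy)propyl)-4,8-dimethylnona-1,5,8-trien-3-ol, via sulfonium betaine 17 (not isolated)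
Conditions: Me3S+ I−, n-BuLi, THF, −10 °C → rt
Reagents that add atoms: trimethylsulfonium iodide, C[S+](C)C.[I-]
Why: The sulfonium ylide opens the epoxide at its CH2 and base-induced loss of Me2S gives the one-carbon-homologated allylic alcohol, with C10 untouched.

Step 11
Reactants: 18 (3S,4R,5Z)-4-(3-(TBDPS-oxy)propyl)-4,8-dimethylnona-1,5,8-trien-3-ol
Product: 19 tert-butyl({(4R,5Z)-4-[(1S)-1-(PMB-oxy)prop-2-en-1-yl]-4,8-dimethylnona-5,8-dien-1-yl}oxy)diphenylsilane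
Conditions: NaH, PMBCl, Bu4NI (cat.), DMF, 0 °C → rt
Reagents that add atoms: 4-methoxybenzyl chloride, COc1ccc(CCl)cc1
Why: Williamson etherification protects C10–OH as an ether that survives fluoride, oxidation and organometallic steps and is removable oxidatively.

Step 12
Reactants: 19 tert-butyl({(4R,5Z)-4-[(1S)-1-(PMB-oxy)prop-2-en-1-yl]-4,8-dimethylnona-5,8-dien-1-yl}oxy)diphenylsilane
Product: 20 tert-butyl(3-{(1R,7S)-7-(PMB-oxy)-1,5-dimethylcyclohepta-2,5-dien-1-yl}propoxy)diphenylsilane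
Conditions: second-generation Grubbs catalyst RuCl2(=CHPh)(PCy3)(H2IMes) (5 mol %), CH2Cl2 (2 mM), 40 °C
Reagents that add atoms: none
Why: Ring-closing olefin metathesis between the vinyl group and the 1,1-disubstituted alkene forms trisubstituted C8=C9 and ring B, preorganised by the cis C5=C6 alkene and driven by loss of ethene.

Step 13
Reactants: 20 tert-butyl(3-{(1R,7S)-7-(PMB-oxy)-1,5-dimethylcyclohepta-2,5-dien-1-yl}propoxy)diphenylsilane
Product: 21 3-{(1R,7S)-7-(PMB-oxy)-1,5-dimethylcyclohepta-2,5-dien-1-yl}propan-1-ol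
Conditions: Bu4NF, THF, rt
Reagents that add atoms: none
Why: Fluoride-induced desilylation frees the primary alcohol while the PMB ether is inert.

Step 14
Reactants: 21 3-{(1R,7S)-7-(PMB-oxy)-1,5-dimethylcyclohepta-2,5-dien-1-yl}propan-1-ol
Product: 22 3-{(1R,7S)-7-(PMB-oxy)-1,5-dimethylcyclohepta-2,5-dien-1-yl}propanal
Conditions: Dess–Martin periodinane, CH2Cl2, 0 °C → rt
Reagents that add atoms: none
Why: Dess–Martin oxidation converts the primary alcohol into the aldehyde without over-oxidation or isomerisation of the skipped diene.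

Step 15
Reactants: 22 3-{(1R,7S)-7-(PMB-oxy)-1,5-dimethylcyclohepta-2,5-dien-1-yl}propanal
Product: 23 3-{(1R,7S)-7-(PMB-oxy)-1,5-dimethylcyclohepta-2,5-dien-1-yl}propanal oxime
Conditions: NH2OH·HCl, NaOAc, EtOH/H2O, rt
Reagents that add atoms: hydroxylamine hydrochloride, [NH3+]O.[Cl-]
Why: Condensation of the aldehyde with hydroxylamine gives the aldoxime, whose E/Z ratio is irrelevant for the next step.

Step 16
Reactants: 23 3-{(1R,7S)-7-(PMB-oxy)-1,5-dimethylcyclohepta-2,5-dien-1-yl}propanal oxime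
Product: 26 (1R,5R,6R,10S)-tricyclic isoxazoline (C4=N–O–C6 bridge on the cis-fused ring A/ring B core; 10-O-PMB), via hydroximoyl chloride 24 (not isolated), via nitrile oxide 25 (not isolated)
Conditions: aq. NaOCl, CH2Cl2, 0 °C → rt
Reagents that add atoms: none
Why: In the intramolecular nitrile oxide–alkene 1,3-dipolar cycloaddition the three-carbon tether on C1 forces suprafacial addition to the face of C5=C6 syn to it, which closes ring A cis-fused and sets C5 and C6 with the C6 oxygen syn to the new C4–C5 bond.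

Step 17
Reactants: 26 (1R,5R,6R,10S)-tricyclic isoxazoline
Product: 28 (1R,5S,6R,10S)-6-hydroxy-10-(PMB-oxy)-1,8-dimethyl-cis-bicyclo[5.3.0]dec-8-en-4-one (daucane numbering), via hydroxy imine 27 (not isolated)
Conditions: Mo(CO)6, MeCN/H2O (15:1), 80 °C
Reagents that add atoms: water, O
Why: Reductive N–O bond cleavage of the isoxazoline and hydrolysis of the imine unveil the β-hydroxy ketone under neutral conditions that spare the alkene and the PMB ether and do not epimerise C5.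

Step 18
Reactants: 28 (1R,5S,6R,10S)-6-hydroxy-10-(PMB-oxy)-1,8-dimethyl-cis-bicyclo[5.3.0]dec-8-en-4-one
Product: 29 (1R,5S,6R,10S)-10-(PMB-oxy)-1,8-dimethyl-6-(TES-oxy)-cis-bicyclo[5.3.0]dec-8-en-4-one
Conditions: Et3SiOTf, 2,6-lutidine, CH2Cl2, −78 °C
Reagents that add atoms: triethylsilyl trifluoromethanesulfonate, CC[Si](CC)(CC)OS(=O)(=O)C(F)(F)F
Why: Silyl triflate O-silylation masks C6–OH, blocking retro-aldol and β-elimination and keeping C6 distinguishable from C10.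

Step 19
Reactants: 29 (1R,5S,6R,10S)-10-(PMB-oxy)-1,8-dimethyl-6-(TES-oxy)-cis-bicyclo[5.3.0]dec-8-en-4-one
Product: 30 (1R,4R,5S,6R,10S)-10-(PMB-oxy)-1,8-dimethyl-4-(propan-2-yl)-6-(TES-oxy)-cis-bicyclo[5.3.0]dec-8-en-4-ol
Conditions: i-PrMgCl, CeCl3, THF, −78 → 0 °C; aq. NH4Cl
Reagents that add atoms: isopropylmagnesium chloride, CC(C)[Mg]Cl
Why: Organocerium 1,2-addition (low basicity suppresses enolisation and reduction) occurs from the convex face anti to the C6 substituent and ring B, giving (4R) with the hydroxyl syn to C6–O.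

Step 20
Reactants: 30 (1R,4R,5S,6R,10S)-10-(PMB-oxy)-1,8-dimethyl-4-(propan-2-yl)-6-(TES-oxy)-cis-bicyclo[5.3.0]dec-8-en-4-ol
Product: 31 (1R,4R,5S,6R,10S)-1,8-dimethyl-4-(propan-2-yl)-6-(TES-oxy)-cis-bicyclo[5.3.0]dec-8-ene-4,10-diol
Conditions: DDQ, CH2Cl2/pH 7 buffer, 0 °C
Reagents that add atoms: none
Why: Oxidative PMB ether cleavage (benzylic hydride abstraction, then hydrolysis) frees C10–OH without touching the silyl ether or the alkene.

Step 21
Reactants: 31 (1R,4R,5S,6R,10S)-1,8-dimethyl-4-(propan-2-yl)-6-(TES-oxy)-cis-bicyclo[5.3.0]dec-8-ene-4,10-diol; 32 (2E)-2-methylbut-2-enoic acid (tiglic acid)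
Product: 34 (1R,4R,5S,6R,10S)-4-hydroxy-1,8-dimethyl-4-(propan-2-yl)-6-(TES-oxy)-cis-bicyclo[5.3.0]dec-8-en-10-yl (2E)-2-methylbut-2-enoate, via mixed anhydride 33 (not isolated)
Conditions: 32, 2,4,6-trichlorobenzoyl chloride, Et3N, THF, rt; then 31, DMAP, toluene, 60 °C
Reagents that add atoms: none
Why: In the Yamaguchi esterification the mixed anhydride acylates the hindered secondary allylic C10–OH under DMAP catalysis, the tertiary C4–OH is inert and the (E)-acyl geometry is the stable one.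

Step 22
Reactants: 34 (1R,4R,5S,6R,10S)-4-hydroxy-1,8-dimethyl-4-(propan-2-yl)-6-(TES-oxy)-cis-bicyclo[5.3.0]dec-8-en-10-yl (2E)-2-methylbut-2-enoate
Product: 35 (1R,4R,5S,6R,10S)-4,6-dihydroxy-1,8-dimethyl-4-(propan-2-yl)-cis-bicyclo[5.3.0]dec-8-en-10-yl (2E)-2-methylbut-2-enoate
Conditions: HF·pyridine, pyridine, THF, 0 °C → rt
Reagents that add atoms: none
Why: Buffered fluoride desilylation removes the TES ether and leaves the allylic tiglate and the tertiary alcohol unchanged.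

Step 23
Reactants: 35 (1R,4R,5S,6R,10S)-4,6-dihydroxy-1,8-dimethyl-4-(propan-2-yl)-cis-bicyclo[5.3.0]dec-8-en-10-yl (2E)-2-methylbut-2-enoate; 36 4-(acetyloxy)benzoyl chloride
Product: 37 (1R,4R,5S,6R,10S)-4-hydroxy-1,8-dimethyl-10-{[(2E)-2-methylbut-2-enoyl]oxy}-4-(propan-2-yl)-cis-bicyclo[5.3.0]dec-8-en-6-yl 4-(acetyloxy)benzoate
Conditions: pyridine, DMAP (cat.), CH2Cl2, 0 °C → rt
Reagents that add atoms: none
Why: DMAP-catalysed acylation by the acid chloride esterifies the secondary C6–OH only, because the tertiary C4–OH is too hindered to react.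

Step 24
Reactants: 37 (1R,4R,5S,6R,10S)-4-hydroxy-1,8-dimethyl-10-{[(2E)-2-methylbut-2-enoyl]oxy}-4-(propan-2-yl)-cis-bicyclo[5.3.0]dec-8-en-6-yl 4-(acetyloxy)benzoate
Product: 38 CNP0273650.13
Conditions: lipase (Candida antarctica lipase B, immobilised), n-BuOH, t-BuOMe, 40 °C
Reagents that add atoms: none
Why: Lipase-catalysed transesterification (alcoholysis) cleaves only the unhindered phenolic acetate, because the hindered tiglate and the aroyl ester do not fit the serine hydrolase active site, releasing the free phenol of the target under neutral conditions.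

**Compound list**
1 | pent-4-yn-1-ol | C#CCCCO | starting material
2 | tert-butyl(pent-4-yn-1-yloxy)diphenylsilane | C#CCCCO[Si](c1ccccc1)(c1ccccc1)C(C)(C)C | intermediate
3 | [5-(TBDPS-oxy)pent-1-yn-1-yl]lithium | [Li]C#CCCCO[Si](c1ccccc1)(c1ccccc1)C(C)(C)C | intermediate (not isolated)
4 | ethyl 6-{[tert-butyl(diphenyl)silyl]oxy}hex-2-ynoate | CCOC(=O)C#CCCCO[Si](c1ccccc1)(c1ccccc1)C(C)(C)C | intermediate
5 | ethyl (2Z)-6-{[tert-butyl(diphenyl)silyl]oxy}-3-methylhex-2-enoate | CCOC(=O)/C=C(/C)CCCO[Si](c1ccccc1)(c1ccccc1)C(C)(C)C | intermediate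
6 | (2Z)-6-{[tert-butyl(diphenyl)silyl]oxy}-3-methylhex-2-en-1-ol | OC/C=C(/C)CCCO[Si](c1ccccc1)(c1ccccc1)C(C)(C)C | intermediate
7 | [(2S,3R)-3-(3-{[tert-butyl(diphenyl)silyl]oxy}propyl)-3-methyloxiran-2-yl]methanol | OC[C@@H]1O[C@]1(C)CCCO[Si](c2ccccc2)(c2ccccc2)C(C)(C)C | intermediate
8 | 3-chloro-2-methylprop-1-ene | C=C(C)CCl | starting material
9 | ethynylmagnesium bromide | C#C[Mg]Br | starting material
10 | 2-methylpent-1-en-4-yne | C=C(C)CC#C | intermediate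
11 | (4-methylpent-4-en-1-yn-1-yl)lithium | [Li]C#CCC(C)=C | intermediate (not isolated)
12 | diethyl(4-methylpent-4-en-1-yn-1-yl)aluminium | CC[Al](CC)C#CCC(C)=C | intermediate (not isolated)
13 | (2R,3R)-3-(3-{[tert-butyl(diphenyl)silyl]oxy}propyl)-3,7-dimethyloct-7-en-4-yne-1,2-diol | OC[C@H](O)[C@](C)(CCCO[Si](c1ccccc1)(c1ccccc1)C(C)(C)C)C#CCC(C)=C | intermediate
14 | (2R,3R,4Z)-3-(3-{[tert-butyl(diphenyl)silyl]oxy}propyl)-3,7-dimethylocta-4,7-diene-1,2-diol | OC[C@H](O)[C@](C)(CCCO[Si](c1ccccc1)(c1ccccc1)C(C)(C)C)/C=C\CC(C)=C | intermediate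
15 | (2R,3R,4Z)-3-(3-{[tert-butyl(diphenyl)silyl]oxy}propyl)-2-hydroxy-3,7-dimethylocta-4,7-dien-1-yl 4-methylbenzenesulfonate | Cc1ccc(cc1)S(=O)(=O)OC[C@H](O)[C@](C)(CCCO[Si](c2ccccc2)(c2ccccc2)C(C)(C)C)/C=C\CC(C)=C | intermediate (not isolated)
16 | tert-butyl({(4R,5Z)-4,8-dimethyl-4-[(2R)-oxiran-2-yl]nona-5,8-dien-1-yl}oxy)diphenylsilane | C1O[C@@H]1[C@](C)(CCCO[Si](c2ccccc2)(c2ccccc2)C(C)(C)C)/C=C\CC(C)=C | intermediate
17 | [(3S,4R,5Z)-4-(3-{[tert-butyl(diphenyl)silyl]oxy}propyl)-4,8-dimethyl-3-oxidonona-5,8-dien-1-yl]dimethylsulfonium (betaine) | C[S+](C)CC[C@H]([O-])[C@](C)(CCCO[Si](c1ccccc1)(c1ccccc1)C(C)(C)C)/C=C\CC(C)=C | intermediate (not isolated)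
18 | (3S,4R,5Z)-4-(3-{[tert-butyl(diphenyl)silyl]oxy}propyl)-4,8-dimethylnona-1,5,8-trien-3-ol | C=C[C@H](O)[C@](C)(CCCO[Si](c1ccccc1)(c1ccccc1)C(C)(C)C)/C=C\CC(C)=C | intermediate
19 | tert-butyl({(4R,5Z)-4-{(1S)-1-[(4-methoxyphenyl)methoxy]prop-2-en-1-yl}-4,8-dimethylnona-5,8-dien-1-yl}oxy)diphenylsilane | C=C[C@H](OCc1ccc(OC)cc1)[C@](C)(CCCO[Si](c2ccccc2)(c2ccccc2)C(C)(C)C)/C=C\CC(C)=C | intermediate
20 | tert-butyl(3-{(1R,7S)-7-[(4-methoxyphenyl)methoxy]-1,5-dimethylcyclohepta-2,5-dien-1-yl}propoxy)diphenylsilane | COc1ccc(CO[C@H]2C=C(C)CC=C[C@@]2(C)CCCO[Si](c3ccccc3)(c3ccccc3)C(C)(C)C)cc1 | intermediate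
21 | 3-{(1R,7S)-7-[(4-methoxyphenyl)methoxy]-1,5-dimethylcyclohepta-2,5-dien-1-yl}propan-1-ol | COc1ccc(CO[C@H]2C=C(C)CC=C[C@@]2(C)CCCO)cc1 | intermediate
22 | 3-{(1R,7S)-7-[(4-methoxyphenyl)methoxy]-1,5-dimethylcyclohepta-2,5-dien-1-yl}propanal | COc1ccc(CO[C@H]2C=C(C)CC=C[C@@]2(C)CCC=O)cc1 | intermediate
23 | 3-{(1R,7S)-7-[(4-methoxyphenyl)methoxy]-1,5-dimethylcyclohepta-2,5-dien-1-yl}propanal oxime (E/Z mixture) | COc1ccc(CO[C@H]2C=C(C)CC=C[C@@]2(C)CCC=NO)cc1 | intermediate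
24 | N-hydroxy-3-{(1R,7S)-7-[(4-methoxyphenyl)methoxy]-1,5-dimethylcyclohepta-2,5-dien-1-yl}propanimidoyl chloride | COc1ccc(CO[C@H]2C=C(C)CC=C[C@@]2(C)CCC(Cl)=NO)cc1 | intermediate (not isolated)
25 | 3-{(1R,7S)-7-[(4-methoxyphenyl)methoxy]-1,5-dimethylcyclohepta-2,5-dien-1-yl}propanenitrile oxide | COc1ccc(CO[C@H]2C=C(C)CC=C[C@@]2(C)CCC#[N+][O-])cc1 | intermediate (not isolated)
26 | (1R,5R,6R,10S)-tricyclic isoxazoline: cis-fused bicyclo[5.3.0]dec-8-ene (daucane numbering) with 1-CH3, 8-CH3, 10-O-PMB and C4 joined to C6 as C4=N–O–C6 | COc1ccc(CO[C@H]2C=C(C)C[C@H]3ON=C4CC[C@]2(C)[C@@H]34)cc1 | intermediate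
27 | (1R,5R,6R,10S)-4-imino-10-[(4-methoxyphenyl)methoxy]-1,8-dimethyl-cis-bicyclo[5.3.0]dec-8-en-6-ol | COc1ccc(CO[C@H]2C=C(C)C[C@@H](O)[C@@H]3[C@@]2(C)CCC3=N)cc1 | intermediate (not isolated)
28 | (1R,5S,6R,10S)-6-hydroxy-10-[(4-methoxyphenyl)methoxy]-1,8-dimethyl-cis-bicyclo[5.3.0]dec-8-en-4-one | COc1ccc(CO[C@H]2C=C(C)C[C@@H](O)[C@@H]3[C@@]2(C)CCC3=O)cc1 | intermediate
29 | (1R,5S,6R,10S)-10-[(4-methoxyphenyl)methoxy]-1,8-dimethyl-6-[(triethylsilyl)oxy]-cis-bicyclo[5.3.0]dec-8-en-4-one | COc1ccc(CO[C@H]2C=C(C)C[C@@H](O[Si](CC)(CC)CC)[C@@H]3[C@@]2(C)CCC3=O)cc1 | intermediate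
30 | (1R,4R,5S,6R,10S)-10-[(4-methoxyphenyl)methoxy]-1,8-dimethyl-4-(propan-2-yl)-6-[(triethylsilyl)oxy]-cis-bicyclo[5.3.0]dec-8-en-4-ol | COc1ccc(CO[C@H]2C=C(C)C[C@@H](O[Si](CC)(CC)CC)[C@@H]3[C@@]2(C)CC[C@@]3(O)C(C)C)cc1 | intermediate
31 | (1R,4R,5S,6R,10S)-1,8-dimethyl-4-(propan-2-yl)-6-[(triethylsilyl)oxy]-cis-bicyclo[5.3.0]dec-8-ene-4,10-diol | O[C@H]1C=C(C)C[C@@H](O[Si](CC)(CC)CC)[C@@H]2[C@@]1(C)CC[C@@]2(O)C(C)C | intermediate
32 | (2E)-2-methylbut-2-enoic acid (tiglic acid) | C/C=C(\C)C(O)=O | starting material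
33 | (2E)-2-methylbut-2-enoic 2,4,6-trichlorobenzoic anhydride | C/C=C(\C)C(=O)OC(=O)c1c(Cl)cc(Cl)cc1Cl | intermediate (not isolated)
34 | (1R,4R,5S,6R,10S)-4-hydroxy-1,8-dimethyl-4-(propan-2-yl)-6-[(triethylsilyl)oxy]-cis-bicyclo[5.3.0]dec-8-en-10-yl (2E)-2-methylbut-2-enoate | C/C=C(\C)C(=O)O[C@H]1C=C(C)C[C@@H](O[Si](CC)(CC)CC)[C@@H]2[C@@]1(C)CC[C@@]2(O)C(C)C | intermediate
35 | (1R,4R,5S,6R,10S)-4,6-dihydroxy-1,8-dimethyl-4-(propan-2-yl)-cis-bicyclo[5.3.0]dec-8-en-10-yl (2E)-2-methylbut-2-enoate | C/C=C(\C)C(=O)O[C@H]1C=C(C)C[C@@H](O)[C@@H]2[C@@]1(C)CC[C@@]2(O)C(C)C | intermediate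
36 | 4-(acetyloxy)benzoyl chloride | CC(=O)Oc1ccc(cc1)C(Cl)=O | starting material
37 | (1R,4R,5S,6R,10S)-4-hydroxy-1,8-dimethyl-10-{[(2E)-2-methylbut-2-enoyl]oxy}-4-(propan-2-yl)-cis-bicyclo[5.3.0]dec-8-en-6-yl 4-(acetyloxy)benzoate | C/C=C(\C)C(=O)O[C@H]1C=C(C)C[C@@H](OC(=O)c2ccc(OC(C)=O)cc2)[C@@H]2[C@@]1(C)CC[C@@]2(O)C(C)C | intermediate
38 | CNP0273650.13 = (3R,3aS,4R,8S,8aR)-3-hydroxy-6,8a-dimethyl-8-{[(2E)-2-methylbut-2-enoyl]oxy}-3-(propan-2-yl)-1,2,3,3a,4,5,8,8a-octahydroazulen-4-yl 4-hydroxybenzoate; daucane descriptors (1R,4R,5S,6R,10S) | C/C=C(\C)C(=O)O[C@H]1C=C(C)C[C@@H](OC(=O)c2ccc(O)cc2)[C@@H]2[C@@]1(C)CC[C@@]2(O)C(C)C | target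

**Totals**
Total step count: 24. Longest linear sequence: 23 steps (steps 1–5 and 7–24 from pent-4-yn-1-ol; step 6 makes the enyne side fragment).

**Three steps most likely to fail, with fallbacks**

Step 7 (alkynylation at the tertiary epoxide carbon; competing C2 attack, ethyl transfer or elimination). The fallback reverses the roles of the two carbon groups, so that the alkyne is already on the alkene and methyl is the nucleophile. It sets out from ynoate 4 (using enyne 10) and returns at diol 13. Anti hydroiodination of 4 (NaI, AcOH, 70 °C) gives ethyl (2Z)-6-{[tert-butyl(diphenyl)silyl]oxy}-3-iodohex-2-enoate F1. Sonogashira coupling with 10 (PdCl2(PPh3)2, CuI, Et3N) gives ethyl (2Z)-3-(3-{[tert-butyl(diphenyl)silyl]oxy}propyl)-7-methylocta-2,7-dien-4-ynoate F2 with retention of geometry. Reduction with i-Bu2AlH gives (2Z)-3-(3-{[tert-butyl(diphenyl)silyl]oxy}propyl)-7-methylocta-2,7-dien-4-yn-1-ol F3. Sharpless epoxidation with the same L-(+)-tartrate catalyst gives [(2S,3R)-3-(4-methylpent-4-en-1-yn-1-yl)-3-(3-{[tert-butyl(diphenyl)silyl]oxy}propyl)oxiran-2-yl]methanol F4. Me3Al (CH2Cl2/hexane, −30 → 0 °C) then delivers methyl to the tertiary, propargylic epoxide carbon with inversion to give 13.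

Step 12 (ring closure to a trisubstituted cycloheptene next to a quaternary centre; slow initiation, dimerisation). The fallback builds in a relay so that the catalyst loads at a remote, unhindered alkene. It sets out from diol 14 and returns at cycloheptadiene 20. Acetalisation of 14 (4-MeOC6H4CH(OMe)2, pyridinium tosylate) gives tert-butyl({(4R,5Z)-4-[(4R)-2-(4-methoxyphenyl)-1,3-dioxolan-4-yl]-4,8-dimethylnona-5,8-dien-1-yl}oxy)diphenylsilane F5. i-Bu2AlH opens it at the less hindered oxygen to (2R,3R,4Z)-3-(3-{[tert-butyl(diphenyl)silyl]oxy}propyl)-2-[(4-methoxyphenyl)methoxy]-3,7-dimethylocta-4,7-dien-1-ol F6. Dess–Martin oxidation gives (2R,3R,4Z)-3-(3-{[tert-butyl(diphenyl)silyl]oxy}propyl)-2-[(4-methoxyphenyl)methoxy]-3,7-dimethylocta-4,7-dienal F7. A Z-selective Wittig reaction with hex-5-en-1-ylidene(triphenyl)phosphorane (phosphonium bromide, NaN(SiMe3)2, THF, −78 °C) gives tert-butyl({(4R,5Z)-4-{(1S,2Z)-1-[(4-methoxyphenyl)methoxy]octa-2,7-dien-1-yl}-4,8-dimethylnona-5,8-dien-1-yl}oxy)diphenylsilane F8. With the same ruthenium catalyst, F8 expels cyclopentene to place the carbene on C9 and closes ring B to 20.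

Step 19 (isopropyl addition to a hindered, enolisable cyclopentanone; reduction or enolisation instead of addition). The fallback uses an sp2 nucleophile without β-hydrogens and then a chemoselective hydrogenation. It sets out from ketone 29 and returns at carbinol 30. Isopropenylmagnesium bromide with CeCl3 (THF, −78 °C) adds from the same convex face to give (1R,4S,5S,6R,10S)-10-[(4-methoxyphenyl)methoxy]-1,8-dimethyl-4-(prop-1-en-2-yl)-6-[(triethylsilyl)oxy]-cis-bicyclo[5.3.0]dec-8-en-4-ol F9. Hydrogenation with RhCl(PPh3)3 (H2 1 atm, benzene, rt) saturates only the 1,1-disubstituted alkene and leaves the trisubstituted ring alkene, giving 30.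

**Further compounds**
F1 | step 7 | ethyl (2Z)-6-{[tert-butyl(diphenyl)silyl]oxy}-3-iodohex-2-enoate | CCOC(=O)/C=C(\I)CCCO[Si](c1ccccc1)(c1ccccc1)C(C)(C)C
F2 | step 7 | ethyl (2Z)-3-(3-{[tert-butyl(diphenyl)silyl]oxy}propyl)-7-methylocta-2,7-dien-4-ynoate | CCOC(=O)/C=C(\C#CCC(C)=C)CCCO[Si](c1ccccc1)(c1ccccc1)C(C)(C)C
F3 | step 7 | (2Z)-3-(3-{[tert-butyl(diphenyl)silyl]oxy}propyl)-7-methylocta-2,7-dien-4-yn-1-ol | OC/C=C(\C#CCC(C)=C)CCCO[Si](c1ccccc1)(c1ccccc1)C(C)(C)C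
F4 | step 7 | [(2S,3R)-3-(4-methylpent-4-en-1-yn-1-yl)-3-(3-{[tert-butyl(diphenyl)silyl]oxy}propyl)oxiran-2-yl]methanol | OC[C@@H]1O[C@@]1(C#CCC(C)=C)CCCO[Si](c2ccccc2)(c2ccccc2)C(C)(C)C
F5 | step 12 | tert-butyl({(4R,5Z)-4-[(4R)-2-(4-methoxyphenyl)-1,3-dioxolan-4-yl]-4,8-dimethylnona-5,8-dien-1-yl}oxy)diphenylsilane (acetal epimers) | COc1ccc(cc1)C2OC[C@H](O2)[C@](C)(CCCO[Si](c3ccccc3)(c3ccccc3)C(C)(C)C)/C=C\CC(C)=C
F6 | step 12 | (2R,3R,4Z)-3-(3-{[tert-butyl(diphenyl)silyl]oxy}propyl)-2-[(4-methoxyphenyl)methoxy]-3,7-dimethylocta-4,7-dien-1-ol | OC[C@H](OCc1ccc(OC)cc1)[C@](C)(CCCO[Si](c2ccccc2)(c2ccccc2)C(C)(C)C)/C=C\CC(C)=C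
F7 | step 12 | (2R,3R,4Z)-3-(3-{[tert-butyl(diphenyl)silyl]oxy}propyl)-2-[(4-methoxyphenyl)methoxy]-3,7-dimethylocta-4,7-dienal | O=C[C@H](OCc1ccc(OC)cc1)[C@](C)(CCCO[Si](c2ccccc2)(c2ccccc2)C(C)(C)C)/C=C\CC(C)=C
F8 | step 12 | tert-butyl({(4R,5Z)-4-{(1S,2Z)-1-[(4-methoxyphenyl)methoxy]octa-2,7-dien-1-yl}-4,8-dimethylnona-5,8-dien-1-yl}oxy)diphenylsilane | C=CCCC/C=C\[C@H](OCc1ccc(OC)cc1)[C@](C)(CCCO[Si](c2ccccc2)(c2ccccc2)C(C)(C)C)/C=C\CC(C)=C
F9 | step 19 | (1R,4S,5S,6R,10S)-10-[(4-methoxyphenyl)methoxy]-1,8-dimethyl-4-(prop-1-en-2-yl)-6-[(triethylsilyl)oxy]-cis-bicyclo[5.3.0]dec-8-en-4-ol | COc1ccc(CO[C@H]2C=C(C)C[C@@H](O[Si](CC)(CC)CC)[C@@H]3[C@@]2(C)CC[C@@]3(O)C(C)=C)cc1
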